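**Retrosynthetic overview**

- Feature used: in each flavone unit the pyranone ring C contains a C2–C3 bond in which C3 was an acetophenone methyl carbon and C2 an aroyl carbonyl carbon. In the acacetin unit this is the 4-methoxybenzoyl carbon; in the apigenin unit it is the carbonyl carbon of the bridging 4-aryloxybenzoyl ring. One bis(aryl ester) of two ortho-acetylphenols therefore holds every carbon of the biflavone.
- Target 13 ⇒ (remove four benzyl groups) biflavone 12 ⇒ (open both O1–C2 bonds) bis(1,3-diketone) 11 ⇒ (cut both C2–C3 bonds) bis(aryl ester) 10.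
- 10 ⇒ (ester cuts) acid 9 + phenol 2; 9 ⇒ 4-methoxybenzoyl chloride 7 + diaryl ether 6.
- 6 ⇒ (diaryl ether C–O cut, aromatic substitution) quinol ketone 4 + tert-butyl 4-fluorobenzoate 5; 4 ⇒ para-hydroxylation of 2, the dibenzyl ether of 2',4',6'-trihydroxyacetophenone 1, which therefore serves twice.
- Ring order: the four benzene rings are bought; the two pyranone rings close together in step 8, after the twofold acyl shift.

Key step: step 7

Remark: tert-butyl 4-fluorobenzoate is taken as a purchasable building block, and the 1,3-diketones are drawn as diketo forms although they should exist largely as chelated enols.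

**Route**

Step 1
Reactants: 1 2',4',6'-trihydroxyacetophenone
Product: 2 1-[2,4-bis(benzyloxy)-6-hydroxyphenyl]ethan-1-one
Conditions: BnBr (2.05 equiv), K2CO3, DMF, 0 °C to rt
Reagents that add atoms: benzyl bromide, BrCc1ccccc1
Why: Williamson etherification in which the 4-OH and one of the two equivalent ortho-OH groups react as phenoxides, while the last ortho-OH is held in a hydrogen bond to the acetyl carbonyl and should stay free when benzyl bromide is limited to two equivalents.

Step 2
Reactants: 2 1-[2,4-bis(benzyloxy)-6-hydroxyphenyl]ethan-1-one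
Product: 4 1-[2,4-bis(benzyloxy)-3,6-dihydroxyphenyl]ethan-1-one, via potassium aryl sulfate 3 (not isolated)
Conditions: K2S2O8, aq KOH, pyridine, 15–20 °C; then aq HCl, Na2SO3, 80 °C, N2
Reagents that add atoms: potassium peroxodisulfate K2S2O8, [K+].[K+].[O-]S(=O)(=O)OOS(=O)(=O)[O-]
Why: Elbs persulfate oxidation, in which the phenoxide of 2 attacks a peroxide oxygen of peroxodisulfate through C3 (the carbon para to the free hydroxyl at C6) to give aryl sulfate 3, and acid hydrolysis of the sulfate then releases the new phenol; ortho attack is only a minor path in this reaction and the benzyl ethers and the ketone are inert to alkaline persulfate.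

Step 3
Reactants: 4 1-[2,4-bis(benzyloxy)-3,6-dihydroxyphenyl]ethan-1-one, 5 tert-butyl 4-fluorobenzoate
Product: 6 tert-butyl 4-[3-acetyl-2,6-bis(benzyloxy)-4-hydroxyphenoxy]benzoate
Conditions: Cs2CO3, DMSO, 110 °C, argon
Reagents that add atoms: none
Why: Nucleophilic aromatic substitution by addition–elimination on the para-ester-activated aryl fluoride, in which the C3 phenoxide of 4 is the stronger nucleophile because it is not conjugated with the acetyl group, whereas the C6 phenoxide is chelated and delocalised into the ketone (the same preference that governs selective 5-O-alkylation of 2,5-dihydroxyacetophenones); the tert-butyl ester is too hindered to be attacked.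

Step 4
Reactants: 6 tert-butyl 4-[3-acetyl-2,6-bis(benzyloxy)-4-hydroxyphenoxy]benzoate, 7 4-methoxybenzoyl chloride
Product: 8 tert-butyl 4-{3-acetyl-2,6-bis(benzyloxy)-4-[(4-methoxybenzoyl)oxy]phenoxy}benzoate
Conditions: pyridine, DMAP (cat.), 0 °C to rt
Reagents that add atoms: none
Why: O-acylation of the chelated phenol through the N-acylpyridinium ion (DMAP-catalysed acylation in pyridine), the usual preparation of the aryl ester for a Baker–Venkataraman shift, with no base present that is strong enough to enolise the ketone.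

Step 5
Reactants: 8 tert-butyl 4-{3-acetyl-2,6-bis(benzyloxy)-4-[(4-methoxybenzoyl)oxy]phenoxy}benzoate
Product: 9 4-{3-acetyl-2,6-bis(benzyloxy)-4-[(4-methoxybenzoyl)oxy]phenoxy}benzoic acid
Conditions: CF3CO2H, CH2Cl2, 0 °C to rt
Reagents that add atoms: none
Why: Acidolysis of the tert-butyl ester by alkyl–oxygen cleavage with loss of 2-methylpropene, conditions under which the aryl 4-methoxybenzoate, the aryl benzyl ethers, the diaryl ether and the ketone should be stable at room temperature.

Step 6
Reactants: 9 4-{3-acetyl-2,6-bis(benzyloxy)-4-[(4-methoxybenzoyl)oxy]phenoxy}benzoic acid, 2 1-[2,4-bis(benzyloxy)-6-hydroxyphenyl]ethan-1-one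
Product: 10 2-acetyl-3,5-bis(benzyloxy)phenyl 4-{3-acetyl-2,6-bis(benzyloxy)-4-[(4-methoxybenzoyl)oxy]phenoxy}benzoate
Conditions: DCC, DMAP, CH2Cl2, rt
Reagents that add atoms: none
Why: Steglich esterification, in which DCC activates the acid as its O-acylisourea and DMAP relays the acyl group to the chelated phenol of 2, under conditions too weakly basic to trigger acyl migration or to cleave the aryl ester already present.

Step 7
Reactants: 10 2-acetyl-3,5-bis(benzyloxy)phenyl 4-{3-acetyl-2,6-bis(benzyloxy)-4-[(4-methoxybenzoyl)oxy]phenoxy}benzoate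
Product: 11 1-[2,4-bis(benzyloxy)-3-(4-{3-[2,4-bis(benzyloxy)-6-hydroxyphenyl]-3-oxopropanoyl}phenoxy)-6-hydroxyphenyl]-3-(4-methoxyphenyl)propane-1,3-dione
Conditions: LiN(SiMe3)2 (6 equiv), THF, −78 °C to 0 °C; then aq HCl
Reagents that add atoms: none
Why: Baker–Venkataraman rearrangement at both ester sites: LiN(SiMe3)2 turns each aryl methyl ketone into its lithium enolate, the enolate carbon adds to the carbonyl of the aroyl ester on the neighbouring phenol oxygen through a six-membered cyclic transition state, and collapse of the tetrahedral alkoxide expels the phenoxide, so that the 4-methoxybenzoyl carbon becomes bonded to the methyl carbon of the central acetophenone (future C2–C3 of the acacetin unit) and the bridging benzoyl carbon to the methyl carbon of the bis(benzyloxy)acetophenone (future C2–C3 of the apigenin unit). The closest known reaction is the amide-base Baker–Venkataraman shift of 2-aroyloxy-4,6-dialkoxyacetophenones, needed here twice in one molecule. No ring is closed and no stereocenter is formed in this step. The selectivity required is that each enolate acylates on its own ortho ester and not across the diaryl ether or between molecules; the short tether makes the intramolecular path far faster, and dilution suppresses intermolecular Claisen condensation. Both esters are aroyl esters without α-hydrogens, the base is non-nucleophilic, and each site takes up a second equivalent of base to form the stabilised β-diketonate, which should drive both migrations to completion and protect the products from further attack.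

Step 8
Reactants: 11 1-[2,4-bis(benzyloxy)-3-(4-{3-[2,4-bis(benzyloxy)-6-hydroxyphenyl]-3-oxopropanoyl}phenoxy)-6-hydroxyphenyl]-3-(4-methoxyphenyl)propane-1,3-dione
Product: 12 5,7-bis(benzyloxy)-6-{4-[5,7-bis(benzyloxy)-4-oxo-4H-chromen-2-yl]phenoxy}-2-(4-methoxyphenyl)-4H-chromen-4-one
Conditions: AcOH, H2SO4 (cat.), 90 °C
Reagents that add atoms: none
Why: Acid-catalysed cyclodehydration in which each phenol freed in step 7 adds to the aryl ketone carbonyl of its diketone (6-exo-trig hemiketal formation) and loss of water gives the 4H-chromen-4-one; because the other ortho oxygen of the central ring is still benzylated, only the hydroxyl para to the aryloxy group can close, which places the diaryl ether at C6.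

Step 9
Reactants: 12 5,7-bis(benzyloxy)-6-{4-[5,7-bis(benzyloxy)-4-oxo-4H-chromen-2-yl]phenoxy}-2-(4-methoxyphenyl)-4H-chromen-4-one
Product: 13 cryptomerin A, 5,7-dihydroxy-6-[4-(5,7-dihydroxy-4-oxo-4H-chromen-2-yl)phenoxy]-2-(4-methoxyphenyl)-4H-chromen-4-one
Conditions: H2 (1 atm), 10% Pd/C, THF–MeOH, rt
Reagents that add atoms: none
Why: Hydrogenolysis of the four aryl benzyl ethers over Pd/C, under which the aryl methyl ether and the diaryl ether are not cleaved and the chromone C2=C3 bonds should not be reduced at one atmosphere and room temperature.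

**Compound list** (all compounds are achiral)

1 | 2',4',6'-trihydroxyacetophenone | CC(=O)c1c(O)cc(O)cc1O | starting material
2 | 1-[2,4-bis(benzyloxy)-6-hydroxyphenyl]ethan-1-one | CC(=O)c1c(O)cc(OCc2ccccc2)cc1OCc1ccccc1 | intermediate
3 | potassium 3-acetyl-2,6-bis(benzyloxy)-4-hydroxyphenyl sulfate | CC(=O)c1c(O)cc(OCc2ccccc2)c(OS(=O)(=O)[O-])c1OCc1ccccc1.[K+] | intermediate
4 | 1-[2,4-bis(benzyloxy)-3,6-dihydroxyphenyl]ethan-1-one | CC(=O)c1c(O)cc(OCc2ccccc2)c(O)c1OCc1ccccc1 | intermediate
5 | tert-butyl 4-fluorobenzoate | CC(C)(C)OC(=O)c1ccc(F)cc1 | starting material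
6 | tert-butyl 4-[3-acetyl-2,6-bis(benzyloxy)-4-hydroxyphenoxy]benzoate | CC(=O)c1c(O)cc(OCc2ccccc2)c(Oc2ccc(cc2)C(=O)OC(C)(C)C)c1OCc1ccccc1 | intermediate
7 | 4-methoxybenzoyl chloride | COc1ccc(cc1)C(Cl)=O | starting material
8 | tert-butyl 4-{3-acetyl-2,6-bis(benzyloxy)-4-[(4-methoxybenzoyl)oxy]phenoxy}benzoate | CC(=O)c1c(OC(=O)c2ccc(OC)cc2)cc(OCc2ccccc2)c(Oc2ccc(cc2)C(=O)OC(C)(C)C)c1OCc1ccccc1 | intermediate
9 | 4-{3-acetyl-2,6-bis(benzyloxy)-4-[(4-methoxybenzoyl)oxy]phenoxy}benzoic acid | CC(=O)c1c(OC(=O)c2ccc(OC)cc2)cc(OCc2ccccc2)c(Oc2ccc(cc2)C(O)=O)c1OCc1ccccc1 | intermediate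
10 | 2-acetyl-3,5-bis(benzyloxy)phenyl 4-{3-acetyl-2,6-bis(benzyloxy)-4-[(4-methoxybenzoyl)oxy]phenoxy}benzoate | CC(=O)c1c(OC(=O)c2ccc(OC)cc2)cc(OCc2ccccc2)c(Oc2ccc(C(=O)Oc3cc(OCc4ccccc4)cc(OCc4ccccc4)c3C(C)=O)cc2)c1OCc1ccccc1 | intermediate
11 | 1-[2,4-bis(benzyloxy)-3-(4-{3-[2,4-bis(benzyloxy)-6-hydroxyphenyl]-3-oxopropanoyl}phenoxy)-6-hydroxyphenyl]-3-(4-methoxyphenyl)propane-1,3-dione | COc1ccc(C(=O)CC(=O)c2c(O)cc(OCc3ccccc3)c(Oc3ccc(C(=O)CC(=O)c4c(O)cc(OCc5ccccc5)cc4OCc4ccccc4)cc3)c2OCc2ccccc2)cc1 | intermediate
12 | 5,7-bis(benzyloxy)-6-{4-[5,7-bis(benzyloxy)-4-oxo-4H-chromen-2-yl]phenoxy}-2-(4-methoxyphenyl)-4H-chromen-4-one | COc1ccc(-c2cc(=O)c3c(OCc4ccccc4)c(Oc4ccc(-c5cc(=O)c6c(OCc7ccccc7)cc(OCc7ccccc7)cc6o5)cc4)c(OCc4ccccc4)cc3o2)cc1 | intermediate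
13 | cryptomerin A | COc1ccc(-c2cc(=O)c3c(O)c(Oc4ccc(-c5cc(=O)c6c(O)cc(O)cc6o5)cc4)c(O)cc3o2)cc1 | target

**Step count and risks**

Total step count: 9.
Longest linear sequence: 9 steps (1 → 2 → 4 → 6 → 8 → 9 → 10 → 11 → 12 → 13); compound 2 is drawn on a second time in step 6.

Steps most likely to fail:

1. Step 2 (para-hydroxylation). The sulfation may stop at low conversion because the benzylated phenoxide is poorly soluble. The hydroquinone product may be oxidised further by persulfate or air. A benzyl ether may be lost during the warm acid hydrolysis of the sulfate. Fallback: setting out from 2, the phenol (para position free) would be oxidised with potassium nitrosodisulfonate K2[ON(SO3)2] in aqueous acetone buffered with KH2PO4 to 2-acetyl-3,5-bis(benzyloxy)-1,4-benzoquinone F1. Reduction of this quinone with aqueous Na2S2O4 in a two-phase mixture with ethyl acetate comes back to the route at 4. This replaces the sulfate transfer by a quinone oxidation–reduction pair and avoids the hot acid.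

2. Step 3 (diaryl ether formation). Addition of the phenoxide, which is flanked by two benzyloxy groups, to the only moderately activated fluoroarene may be slow. Air oxidation of the hydroquinone dianion and arylation at the chelated oxygen could then compete. Fallback: setting out from 4, the uncatalysed substitution would be replaced by a copper-catalysed Ullmann-type ether synthesis with tert-butyl 4-iodobenzoate (CuI, picolinic acid, K3PO4, DMSO, 80–90 °C, argon), a coupling that tolerates doubly ortho-substituted phenols. It comes back to the route at 6 and makes no new compound (F0).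

3. Step 7 (twofold acyl shift). The sequence may stall after one migration. An aryl ester may be cleaved by adventitious hydroxide before it migrates. Acyl transfer between molecules may scramble the two aroyl groups. Fallback: the two shifts are run one after the other, setting out from 8.
   - A single Baker–Venkataraman shift (LiN(SiMe3)2, THF) would give tert-butyl 4-{2,6-bis(benzyloxy)-4-hydroxy-3-[3-(4-methoxyphenyl)-3-oxopropanoyl]phenoxy}benzoate F2.
   - AcOH with catalytic H2SO4 at 90 °C should close the first pyranone and cleave the tert-butyl ester in the same operation, giving 4-{[5,7-bis(benzyloxy)-2-(4-methoxyphenyl)-4-oxo-4H-chromen-6-yl]oxy}benzoic acid F3.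
   - DCC/DMAP esterification with 2 gives 2-acetyl-3,5-bis(benzyloxy)phenyl 4-{[5,7-bis(benzyloxy)-2-(4-methoxyphenyl)-4-oxo-4H-chromen-6-yl]oxy}benzoate F4.
   - A second shift with LiN(SiMe3)2 gives 5,7-bis(benzyloxy)-6-(4-{3-[2,4-bis(benzyloxy)-6-hydroxyphenyl]-3-oxopropanoyl}phenoxy)-2-(4-methoxyphenyl)-4H-chromen-4-one F5.
   - Cyclodehydration under the conditions of step 8 comes back to the route at 12.

Further compounds
F1 | step 2 | 2-acetyl-3,5-bis(benzyloxy)-1,4-benzoquinone | CC(=O)C1=C(OCc2ccccc2)C(=O)C(OCc2ccccc2)=CC1=O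
F0 | step 3 | none | none
F2 | step 7 | tert-butyl 4-{2,6-bis(benzyloxy)-4-hydroxy-3-[3-(4-methoxyphenyl)-3-oxopropanoyl]phenoxy}benzoate | COc1ccc(C(=O)CC(=O)c2c(O)cc(OCc3ccccc3)c(Oc3ccc(C(=O)OC(C)(C)C)cc3)c2OCc2ccccc2)cc1
F3 | step 7 | 4-{[5,7-bis(benzyloxy)-2-(4-methoxyphenyl)-4-oxo-4H-chromen-6-yl]oxy}benzoic acid | COc1ccc(-c2cc(=O)c3c(OCc4ccccc4)c(Oc4ccc(C(=O)O)cc4)c(OCc4ccccc4)cc3o2)cc1
F4 | step 7 | 2-acetyl-3,5-bis(benzyloxy)phenyl 4-{[5,7-bis(benzyloxy)-2-(4-methoxyphenyl)-4-oxo-4H-chromen-6-yl]oxy}benzoate | COc1ccc(-c2cc(=O)c3c(OCc4ccccc4)c(Oc4ccc(C(=O)Oc5cc(OCc6ccccc6)cc(OCc6ccccc6)c5C(C)=O)cc4)c(OCc4ccccc4)cc3o2)cc1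
F5 | step 7 | 5,7-bis(benzyloxy)-6-(4-{3-[2,4-bis(benzyloxy)-6-hydroxyphenyl]-3-oxopropanoyl}phenoxy)-2-(4-methoxyphenyl)-4H-chromen-4-one | COc1ccc(-c2cc(=O)c3c(OCc4ccccc4)c(Oc4ccc(C(=O)CC(=O)c5c(O)cc(OCc6ccccc6)cc5OCc5ccccc5)cc4)c(OCc4ccccc4)cc3o2)cc1
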